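**Strategy**

Ring C is disconnected to carbon dioxide, a two-carbon acetylene equivalent and an N-acyl amino acid. The twelve-membered ring of premarineosin A runs through C2, N1 and C5 of pyrrole ring C; these three atoms correspond to the α-carbon, the nitrogen and the acyl carbon of an amide, so the strained pyrrolophane can be assembled first as an unstrained macrolactam. In one operation the derived bridged münchnone takes up phenyl vinyl sulfone and loses CO2 and sulfinic acid, creating ring C with its C2–C3 and C4–C5 bonds. The precursor is a trans-fused δ-lactone/twelve-membered N-(2,4-dimethoxybenzyl) lactam carrying a free carboxyl group on the carbon next to nitrogen. The lactone carbonyl later becomes the spiro carbon of ring B.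

Key step: step 7

Remark: the amino acid carbon made in step 3 is carried as a mixture of epimers and drawn without configuration, because step 7 turns it into an sp2 ring carbon; the alkene of 13 is an E/Z mixture that step 6 removes.

Numbering used below: lactone/tetrahydropyran O1, C2 (carbonyl, later spiro carbon), C3 (bears ring C), C4 (bears the chain), C5, C6 (bears methyl). Ring C: C2 bears the tetrahydropyran carbon, C5 the heptamethylene chain. DMB = 2,4-dimethoxybenzyl.

Design points: the carboxyl group is masked as a benzyl ester, so it is freed by hydrogenolysis with no base near the epimerisable C3. The macrolactam is closed by metathesis after an easy intermolecular N-acylation, not by lactamisation of a hindered secondary amine. Ozone is avoided in the presence of the pyrrole.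

**Route**

Step 1
Reactants: 1 (S)-parasorbic acid; 2 5-bromo-1-pentene
Product: 4 (4S,6S)-6-methyl-4-(pent-4-en-1-yl)tetrahydro-2H-pyran-2-one, via pent-4-enylmagnesium bromide 3 (not isolated)
Conditions: 2, Mg, THF, rt; then 1, CuBr·SMe2 (10 mol %), THF, −78 to −40 °C; aq NH4Cl
Reagents that add atoms: none
Why: Copper-catalysed conjugate addition of the Grignard reagent to the unsaturated lactone occurs axially on the face of the half-chair opposite the C6 methyl group, which sets C4 trans to C6 (4S).

Step 2
Reactants: 5 dibenzyl L-tartrate; 6 2,4-dimethoxybenzylamine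
Product: 8 benzyl (E)-2-[(2,4-dimethoxybenzyl)imino]acetate, via benzyl glyoxylate 7 (not isolated)
Conditions: 5 (0.5 equiv), H5IO6, Et2O, rt; filter; then 6, MgSO4, CH2Cl2, 0 °C to rt; used crude
Reagents that add atoms: none
Why: Glycol cleavage of the tartrate (Malaprade reaction) gives two equivalents of the glyoxylate, which condenses with the primary amine to the imine; the imine is used crude because α-imino esters hydrolyse on silica.

Step 3
Reactants: 4; 8
Product: 10 benzyl 2-[(2,4-dimethoxybenzyl)amino]-2-[(3S,4S,6S)-6-methyl-2-oxo-4-(pent-4-en-1-yl)tetrahydro-2H-pyran-3-yl]acetate (both epimers at the amino acid carbon), via lithium enolate 9 (not isolated)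
Conditions: LiN(SiMe3)2 (1.05 equiv), THF, −78 °C; then 8 (1.3 equiv), −78 °C; AcOH, −78 °C
Reagents that add atoms: none
Why: Mannich addition of the lithium lactone enolate to the activated α-imino ester should take place anti to the C4 side chain and set C3 trans to C4 (3S), while the cold quench keeps the lithium amide from closing a β-lactam onto the lactone.

Step 4
Reactants: 10; 11 pent-4-enoyl chloride
Product: 12 benzyl 2-[N-(2,4-dimethoxybenzyl)pent-4-enamido]-2-[(3S,4S,6S)-6-methyl-2-oxo-4-(pent-4-en-1-yl)tetrahydro-2H-pyran-3-yl]acetate
Conditions: pyridine, DMAP (10 mol %), CH2Cl2, 0 °C to rt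
Reagents that add atoms: none
Why: DMAP-catalysed N-acylation of the hindered secondary amine by an unhindered acid chloride is intermolecular and fast, and it installs the acyl carbon that becomes C5 of ring C.

Step 5
Reactants: 12
Product: 13 unsaturated twelve-membered N-DMB macrolactam benzyl ester fused trans to the δ-lactone (E/Z mixture)
Conditions: second-generation Grubbs catalyst RuCl2(=CHPh)(PCy3)(H2IMes) (5 mol %), CH2Cl2 (2 mM), 40 °C
Reagents that add atoms: none
Why: Ring-closing olefin metathesis of two unhindered terminal alkenes at high dilution should close the twelve-membered lactam, helped by the gauche trans arrangement of the two arms on the lactone and the turn of the tertiary amide.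

Step 6
Reactants: 13
Product: 14 lactone-fused twelve-membered N-DMB macrolactam carboxylic acid (3S,4S,6S; amino acid carbon as a mixture)
Conditions: H2 (1 atm), 10% Pd/C, EtOAc, rt
Reagents that add atoms: none
Why: Heterogeneous catalytic hydrogenation saturates the alkene and hydrogenolyses the benzyl ester in one neutral operation that leaves the lactone, the N-benzyl amide and the C3 centre untouched.

Step 7
Reactants: 14; 15 phenyl vinyl sulfone
Product: 19 N-DMB pyrrolophane lactone, via münchnone 16 (not isolated), via cycloadduct 17 (not isolated), via sulfonyl dihydropyrrole 18 (not isolated)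
Conditions: Ac2O (10 equiv), 15 (5 equiv), PhMe, 90 °C, slow addition of 14
Reagents that add atoms: none
Why: Proposed new method: acetic anhydride turns the acid into a mixed anhydride, the amide oxygen closes onto it and loss of the alpha proton gives the mesoionic oxazolium olate 16, a cyclic azomethine ylide whose two carbon termini (former acyl carbon and former alpha carbon) are already joined by the nine-atom bridge; the closest known reaction is the Huisgen cycloaddition of monocyclic or N,C4-fused münchnones with vinyl sulfones and nitroalkenes as acetylene equivalents, which has not been shown for a dipole bridged between C2 and C4. Concerted [3+2] addition of 15 to these termini on the face away from the bridge gives bicycle 17, which loses carbon dioxide by cycloreversion to dihydropyrrole 18, and elimination of benzenesulfinic acid aromatises it. Ring C is therefore closed by an intermolecular two-bond annulation onto a macrocycle that already exists, so no macrocyclisation has to fight the strain of the pyrrolophane, and C2, N and C5 of the new ring sit in the twelve-membered ring exactly as the carbon termini and nitrogen of the dipole did. No stereocentre is formed: the amino acid carbon becomes sp2 and both new ring carbons end as CH, so regio- and endo/exo selectivity are irrelevant. The step needs chemoselectivity (trapping of the dipole before it dimerises, tautomerises or is C-acetylated), which excess dipolarophile, slow addition of 14 and the absence of base secure, and it needs the lactone C3 centre to stay trans to C4, which is its thermodynamically preferred arrangement should it enolise.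

Step 8
Reactants: 19
Product: 20 N-unsubstituted pyrrolophane lactone (3S,4S,6S)
Conditions: TFA/CH2Cl2 (1:1), anisole (10 equiv), 0 °C to rt
Reagents that add atoms: none
Why: Acidolytic N-debenzylation should proceed by C-protonation of the electron-rich pyrrole and ionisation of the pyrrolium ion to the stabilised dimethoxybenzyl cation, which anisole traps by Friedel–Crafts alkylation, on a substrate whose lactone is inert to anhydrous acid.

Step 9
Reactants: 20; 21 methyl (E)-3-methoxyacrylate
Product: 23 spiro methyl tetronate (4-methoxybutenolide spiro-fused at the former lactone carbon; both spiro epimers), via methyl 3-lithio-3-methoxyacrylate 22 (not isolated)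
Conditions: LiN(i-Pr)2 (3.2 equiv), 21 (3.2 equiv), THF, −95 °C; then 20, −95 to −30 °C; aq NH4Cl
Reagents that add atoms: none
Why: 1,2-Addition of the chelated α-alkoxyvinyllithium to the lactone carbonyl (the first equivalent deprotonates the pyrrole N–H) gives a lithium hemiketalate that lactonises onto the cis ester on warming, the tetronate synthesis known for aldehydes and ketones; the spiro centre is reset in step 10, and any uncyclised keto ester converges there.

Step 10
Reactants: 23
Product: 25 spiro lactam (4-methoxy-3-pyrrolin-2-one whose C5 is the N,O-spiro carbon; spiro R), via hydroxy lactam 24 (not isolated)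
Conditions: NH3 (7 M in MeOH), 0 °C to rt; evaporate; PPTS (20 mol %), 4 Å MS, CH2Cl2, rt
Reagents that add atoms: ammonia, N
Why: Ammonolysis of the acyl ketal and ring–chain tautomerism give 24, and mild acid closes the N,O-spiroketal through the cyclic oxocarbenium or N-acyliminium ion; because the trans-fused macrocycle holds the C3 and C4 substituents equatorial, the C–N bond should take the axial anomeric position, which is the R spiro configuration of the target (stronger acid would equilibrate towards the same isomer).

Step 11
Reactants: 25
Product: 26 cyclic imidoyl triflate of ring B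
Conditions: Tf2O (1.2 equiv), 2,6-di-tert-butyl-4-methylpyridine (2 equiv), CH2Cl2, −78 to 0 °C
Reagents that add atoms: trifluoromethanesulfonic anhydride, O=S(=O)(OS(=O)(=O)C(F)(F)F)C(F)(F)F
Why: O-Sulfonylation of the nucleophilic vinylogous-carbamate lactam oxygen followed by N-deprotonation by the hindered base gives the neutral imidoyl triflate, a known activation of 4-methoxy-3-pyrrolin-2-ones, and the low temperature and base keep the cationic intermediate short-lived.

Step 12
Reactants: 26; 27 N-Boc-pyrrol-2-ylboronic acid
Product: 29 premarineosin A, via N-Boc premarineosin A 28 (not isolated)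
Conditions: Pd(PPh3)4 (10 mol %), K2CO3, dioxane/H2O, 85 °C; then MeOH, 50 °C
Reagents that add atoms: none
Why: Suzuki–Miyaura coupling of the imidoyl triflate with the pyrrolylboronic acid forms the bond between rings A and B, and carbonate-mediated methanolysis of the N-acylpyrrole-type carbamate frees ring A without touching the spiroaminal.

**Compound list**

1 | (S)-parasorbic acid | C[C@H]1CC=CC(=O)O1 | starting material
2 | 5-bromo-1-pentene | C=CCCCBr | starting material
3 | pent-4-enylmagnesium bromide | C=CCCC[Mg]Br | intermediate
4 | (4S,6S)-6-methyl-4-(pent-4-en-1-yl)tetrahydro-2H-pyran-2-one | O=C1O[C@@H](C)C[C@H](CCCC=C)C1 | intermediate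
5 | dibenzyl L-tartrate | O=C(OCc1ccccc1)[C@H](O)[C@@H](O)C(=O)OCc1ccccc1 | starting material
6 | 2,4-dimethoxybenzylamine | NCc1ccc(OC)cc1OC | starting material
7 | benzyl glyoxylate | O=CC(=O)OCc1ccccc1 | intermediate
8 | benzyl (E)-2-[(2,4-dimethoxybenzyl)imino]acetate | COc1ccc(C/N=C/C(=O)OCc2ccccc2)c(OC)c1 | intermediate
9 | lithium enolate of 4 | [Li]OC1=C[C@@H](CCCC=C)C[C@H](C)O1 | intermediate
10 | Mannich amine: benzyl 2-(DMB-amino)-2-[(3S,4S,6S)-lactonyl]acetate | O=C1O[C@@H](C)C[C@H](CCCC=C)[C@H]1C(NCc2ccc(OC)cc2OC)C(=O)OCc3ccccc3 | intermediate
11 | pent-4-enoyl chloride | C=CCCC(=O)Cl | starting material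
12 | diene amide: N-DMB-N-pent-4-enoyl derivative of 10 | O=C1O[C@@H](C)C[C@H](CCCC=C)[C@H]1C(N(Cc2ccc(OC)cc2OC)C(=O)CCC=C)C(=O)OCc3ccccc3 | intermediate
13 | unsaturated twelve-membered macrolactam benzyl ester (E/Z) | O=C2O[C@@H](C)C[C@@H]1CCCC=CCCC(=O)N(Cc3ccc(OC)cc3OC)C(C(=O)OCc3ccccc3)[C@H]12 | intermediate
14 | lactone-fused twelve-membered N-DMB macrolactam acid | O=C2O[C@@H](C)C[C@@H]1CCCCCCCC(=O)N(Cc3ccc(OC)cc3OC)C(C(=O)O)[C@H]12 | intermediate
15 | phenyl vinyl sulfone | C=CS(=O)(=O)c1ccccc1 | starting material
16 | ansa-bridged münchnone (1,3-oxazolium-5-olate bridged C2 to C4) | O=C2O[C@@H](C)C[C@@H]1CCCCCCCC3=[N+](Cc4ccc(OC)cc4OC)C(=C([O-])O3)[C@H]12 | intermediate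
17 | bicyclic cycloadduct (one regioisomer drawn; both converge) | O=C2O[C@@H](C)C[C@@H]1CCCCCCCC34OC(=O)C(N3Cc5ccc(OC)cc5OC)(CC4S(=O)(=O)c5ccccc5)[C@H]12 | intermediate
18 | phenylsulfonyl dihydropyrrole after loss of CO2 (one isomer drawn) | O=C2O[C@@H](C)C[C@@H]1CCCCCCCC3C(S(=O)(=O)c4ccccc4)C=C(N3Cc4ccc(OC)cc4OC)[C@H]12 | intermediate
19 | N-DMB pyrrolophane lactone | O=C2O[C@@H](C)C[C@@H]1CCCCCCCc3ccc(n3Cc4ccc(OC)cc4OC)[C@H]12 | intermediate
20 | N-unsubstituted pyrrolophane lactone | O=C2O[C@@H](C)C[C@@H]1CCCCCCCc3ccc([nH]3)[C@H]12 | intermediate
21 | methyl (E)-3-methoxyacrylate | CO/C=C/C(=O)OC | starting material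
22 | methyl 3-lithio-3-methoxyacrylate (lithium cis to the ester) | CO/C([Li])=C/C(=O)OC | intermediate
23 | spiro methyl tetronate (spiro epimers) | COC1=CC(=O)OC12O[C@@H](C)C[C@@H]1CCCCCCCc3ccc([nH]3)[C@H]12 | intermediate
24 | hydroxy lactam (5-hydroxy-4-methoxy-3-pyrrolin-2-one with free secondary alcohol; ring–chain mixture) | COC1=CC(=O)NC1(O)[C@@H]1c2ccc(CCCCCCC[C@H]1C[C@H](C)O)[nH]2 | intermediate
25 | spiro lactam (spiro R) | COC1=CC(=O)N[C@]12O[C@@H](C)C[C@@H]1CCCCCCCc3ccc([nH]3)[C@H]12 | intermediate
26 | ring B imidoyl triflate | COC1=CC(OS(=O)(=O)C(F)(F)F)=N[C@]12O[C@@H](C)C[C@@H]1CCCCCCCc3ccc([nH]3)[C@H]12 | intermediate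
27 | N-Boc-pyrrol-2-ylboronic acid | CC(C)(C)OC(=O)n1cccc1B(O)O | starting material
28 | N-Boc premarineosin A (Boc on ring A) | COC1=CC(c2cccn2C(=O)OC(C)(C)C)=N[C@]12O[C@@H](C)C[C@@H]1CCCCCCCc3ccc([nH]3)[C@H]12 | intermediate
29 | premarineosin A | COC1=CC(c2ccc[nH]2)=N[C@]12O[C@@H](C)C[C@@H]1CCCCCCCc3ccc([nH]3)[C@H]12 | target

**Step count and risks**

Total: 12 steps. Longest linear sequence: 11 steps (steps 1 and 3 to 12, from (S)-parasorbic acid); step 2 is a one-step side branch.

Steps most likely to fail:

1. Step 7 (key step). The bridged dipole may not form, because the oxazolium ring must become planar inside the twelve-membered ring, or it may be consumed by self-condensation or C-acetylation before the alkene adds. The fallback uses only known chemistry and moves the macrocyclisation behind an ordinary, unbridged münchnone cycloaddition. It sets out from 12: saponification with LiOH in THF/H2O and acidification, on which the δ-hydroxy acid relactonises, should give the diene acid F1. Ac2O and 15 at 90 °C should convert F1 through its unbridged münchnone into the 2,5-dialkenyl N-DMB pyrrole lactone F2. Ring-closing metathesis with the second-generation Grubbs catalyst at high dilution should give the unsaturated pyrrolophane F3, and H2 over Pd/C returns to the route at 19.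

2. Step 9. The cold-only vinyllithium may deprotonate the lactone at C3 instead of adding, may fail to reach the hindered carbonyl before it decomposes, or may add twice after ring opening. The fallback changes the electrophile to an acyclic amide with a less acidic α-hydrogen and a chelate-stabilised adduct. It sets out from 20: AlMe3 and MeNHOMe·HCl in CH2Cl2 should open the lactone to the hydroxy Weinreb amide F4. Excess 22 at −95 °C and aqueous work-up should give the (E)-keto ester F5, which exists partly as its lactol. NH3 in MeOH and then PPTS close the hydroxy lactam 24 and return to the route at 25.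

3. Step 11. The activated lactam may be attacked by the β-carbon or N–H of pyrrole ring C (six-membered Friedel–Crafts closure), or the imidoyl triflate may hydrolyse back to 25 during isolation or coupling. The fallback avoids any cationic activation. It sets out from 25: Lawesson's reagent in THF should give the thiolactam F6, and MeI with K2CO3 in acetone the methylthio imidate F7. Liebeskind–Srogl coupling of F7 with 27 (Pd2(dba)3, tri(2-furyl)phosphine, copper thiophene-2-carboxylate of monovalent copper, Cu(O2CC4H3S), THF, 50 °C) returns to the route at 28, which is deprotected to 29 as in step 12.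

Further compounds
F1 | step 7 | diene acid: free carboxylic acid of 12 | O=C1O[C@@H](C)C[C@H](CCCC=C)[C@H]1C(N(Cc2ccc(OC)cc2OC)C(=O)CCC=C)C(=O)O
F2 | step 7 | N-DMB 2-(lactonyl)-5-(but-3-enyl)pyrrole with pent-4-enyl on lactone C4 | O=C1O[C@@H](C)C[C@H](CCCC=C)[C@H]1c2ccc(CCC=C)n2Cc3ccc(OC)cc3OC
F3 | step 7 | unsaturated N-DMB pyrrolophane lactone (E/Z) | O=C2O[C@@H](C)C[C@@H]1CCCC=CCCc3ccc(n3Cc4ccc(OC)cc4OC)[C@H]12
F4 | step 9 | hydroxy Weinreb amide from opening of 20 | CON(C)C(=O)[C@@H]1c2ccc(CCCCCCC[C@H]1C[C@H](C)O)[nH]2
F5 | step 9 | (E)-keto ester: methyl 3-methoxy-4-oxobut-2-enoate acylated by the pyrrolophane carbon (open form drawn) | COC(=O)/C=C(\C(=O)[C@@H]1c2ccc(CCCCCCC[C@H]1C[C@H](C)O)[nH]2)OC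
F6 | step 11 | spiro thiolactam | COC1=CC(=S)N[C@]12O[C@@H](C)C[C@@H]1CCCCCCCc3ccc([nH]3)[C@H]12
F7 | step 11 | ring B methylthio imidate | COC1=CC(SC)=N[C@]12O[C@@H](C)C[C@@H]1CCCCCCCc3ccc([nH]3)[C@H]12
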